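Its constants are assumed; the rest is arithmetic.

2.00 is the ratio of the constant of the first exchange to that of the second, and the turn of this row can be reckoned from it.

    starting complex + complex with one exchanged → side product (k1 = 0.026 M⁻¹ s⁻¹)
    starting complex + incoming ligand → leaving ligand + complex with one exchanged (k2 = 0.044 M⁻¹ s⁻¹)
    complex with one exchanged + incoming ligand → leaving ligand + complex with two exchanged (k3 = 0.022 M⁻¹ s⁻¹)

| flask | starting complex | incoming ligand | time |
|---|---|---|---|
| north | 0.25 M | 0.120 M | 1.5 min |
| west | 0.25 M | 0.250 M | 1.5 min |
| north-west | 0.25 M | 0.500 M | 1.5 min |
| south | 0.25 M | 1.00 M | 1.5 min |
| north-east | 0.25 M | 2.00 M | 1.5 min |

- amount of complex with one exchanged at the end, in percent of the starting complex charged for north, west, north-west, south, north-east, in this order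
- the course of these numbers from the first flask to the last (hardly changes / falls, then rises / falls all the way / rises, then falls / rises all the way)

- in percentages every species weighs as the starting complex in it: one side product counts as two
- "hardly changes" means that all values lie within two and a half points (for a concentration: within two and a half percent of the largest)
- run time (north): 1.5 min
- a step back or a flat step of under half a point counts as no turn

My own reckoning sets the side product aside and compares two times: the run time, 1.5 min, and the peak time, when the complex with one exchanged tops out.

1. With free ligand held steady, both exchanges are pseudo-first-order. The peak time is then the logarithm of the ratio, divided by the difference of the constants and by the ligand level.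

2. With ligand steady, the fraction with one exchanged depends on level and time through their product, so the row tops where peak time equals run time. That needs a free level of 1.40 equivalents of the starting complex charged.

3. But ligand is consumed, so go round once more. At the peak the fractions are 0.250 starting complex, 0.500 with one exchanged, and the rest with two exchanged, and together these have used one equivalent of ligand.

4. I take the mean free level as 0.5 equivalent below the charge. This gives the turning charge, the ligand charge at which run time equals peak time at the mean free level: 1.90 equivalents.

5. North-west, at 2.00 equivalents, stands just above it, so I expect the row to rise, then fall, with its top at north-west.

The forecast gives 18.5%, 31%, 39%, 31% and 7%, course rises, then falls, arguing that “with little ligand its formation is limited by ligand supply”.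

The simulation gives 18.6%, 31.9%, 41.2%, 30.4% and 6.80%, course rises, then falls. The row turns at 2.13 equivalents against my turning charge of 1.90, so north-west stands just below the turn, not above it as I reckoned. North-east, charged with 8.00 equivalents, lies at 4.21 times the turning charge. North-east still shows 6.80% of complex with one exchanged mainly because it is read at 1.50 min and not at 15.0 min, when its reading is 0%.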